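Partner that has gone to homo dimer cannot come back to turn the catalyst, and that was the loss I had to reckon with.

common to all: precatalyst 20 mM

|  | starting material | partner | time | remark |
|---|---|---|---|---|
| dawn | 0.20 M | 0.240 M (fed, over 2.00 min) | 4.0 min | a stirred flask in which partner is dosed at a steady rate over 2.00 min without added volume, worked up at 4.0 min |
| midnight | 0.20 M | 0.240 M | 4.0 min | everything together in a closed stirred flask, run for 4.0 min |
| summer | 0.20 M | 0.240 M |  | a single well-mixed tank run continuously and read at steady state, 4.0 min in it on average |
| winter | 0.20 M (fed, over 2.00 min) | 0.240 M | 4.0 min | all but starting material at the start; starting material goes in evenly over 2.00 min, the run ends at 4.0 min |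

    catalyst intermediate A → catalyst intermediate B (k1 = 1.2 s⁻¹)
    2 partner → homo dimer (k2 = 0.38 L mol⁻¹ s⁻¹)
    partner + precatalyst → free catalyst + spent reagent (k3 = 0.25 L mol⁻¹ s⁻¹)
    catalyst intermediate C → free catalyst + product (k4 = 69 s⁻¹)
    starting material + free catalyst → catalyst intermediate A (k5 = 4.7 L mol⁻¹ s⁻¹)
    partner + catalyst intermediate B → catalyst intermediate C (k6 = 0.96 L mol⁻¹ s⁻¹)

* the set-up with the highest amount of product at the outlet or at the end, in percent of the starting material put in ("none" if the first two lie within 2 percentage points) (dawn / midnight / summer / winter / none)
* amount of product at the outlet or at the end, in percent of the starting material put in, dawn
* amount of product at the outlet or at the end, in percent of the starting material put in, midnight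
* amount of product at the outlet or at the end, in percent of the starting material put in, summer
* amount of product at the outlet or at the end, in percent of the starting material put in, winter

- where a step has two of a species, its rate is k times that concentration squared, and two are used at each turn
- the stated concentrations are those of everything mixed, before any reaction; amounts are the same in each set-up
- the feed brings no volume worth counting
- run time (dawn): 4.0 min

My hand went as far as midnight. Catalyst released from precatalyst should wait in catalyst intermediate B, the resting state, because its half-life by the step with partner as charged is longer than that of catalyst intermediate A by its own step and that of free catalyst meeting starting material as charged. Product and activation both run on partner, so I divided one rate by the other, and partner and time dropped out. What remained was the leverage G, the charged catalyst over the charged starting material, times the ratio of the two rate constants: 0.384. With y the product as a fraction of starting material, r the fraction of precatalyst left and f the fraction gone: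

y = G × (−ln r − f)

For the ceiling, I gave partner no loss other than dimerising, which left r at 28.6%:

y below 20.6%

For the floor, I let the catalyst eat partner as if its whole charge stood in catalyst intermediate B, which overstates the use of partner because activation has the smaller rate constant. That left r at 46.3%. I also counted catalyst in the ring as sitting in catalyst intermediate B for the share it has at the charged concentrations, with free catalyst and catalyst intermediates A and C counted, 69.4%:

y above 6.22%

The forecast, noting that “partner also dimerises quickly”, gave 25% for dawn, 11.3% for midnight, 35.8% for summer and 11.5% for winter, and chose summer. Its midnight figure stood inside my bracket.

The simulation gave 25.9% for dawn, 10.8% for midnight, 35.2% for summer and 8.42% for winter, so the best set-up was summer.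

Midnight's 39.7% of precatalyst left at 4.00 min gives 12.3% by the rule, against the 10.8% found. The neighbour of winter charged with 0.0050 M of precatalyst, with 31.6% left, gives 4.49% by the rule, and it made 3.32%. Midnight had nearly come to rest at 4.00 min, with partner at 0.312% of its charge, falling to 0% by 40.0 min. Over that stretch precatalyst went to 39.2%, which the rule values at 0.31 percentage points, and the product rose by 0.31 points.

The constants are invented; no experiment stands behind them.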